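## Retrosynthetic overview

- 11 ⇐ 9 (removal of two pivalates) ⇐ 10 (reductive rearomatisation) ⇐ 8 (double para-oxidation in MeOH). Both C8–O bonds are made late, on the finished flavone.
- Feature used: in 8, C8 is the only hydrogen-bearing carbon of ring A and lies para to the free O5–H. Oxidising that phenol in methanol places oxygen at C8, and ketal 10 already differentiates the para oxygens (O8 alkylated, O5 a ketone).
- 8 ⇐ 7 ⇐ 6: BCl3 frees O5 (peri to C4=O) together with the ring B benzyl ethers. Ring B is then masked as the electron-poor bis-pivalate.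
- 6 ⇐ 5 ⇐ 2 + 4: a Claisen–Schmidt condensation joins rings A and B, and I2/DMSO closes ring C.
- Ring order: rings A and B are bought as arenes (1, 3). Ring C is the only ring formed (step 4), and the key step closes no ring.

Key step: step 7

Remark: the target has no stereocentre. The only stereodescriptor in the route is the E alkene of chalcone 5, which disappears when ring C closes.

## Route

Step 1
Reactants: 1 3,4,5-trimethoxyphenol
Product: 2 1-(6-hydroxy-2,3,4-trimethoxyphenyl)ethan-1-one
Conditions: Ac2O (1.3 equiv), BF3·OEt2 (excess), 70 °C; then H2O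
Reagents that add atoms: acetic anhydride, CC(=O)OC(C)=O
Why: Friedel–Crafts (Fries-type) C-acylation at one of the two symmetry-equivalent free positions ortho to the phenol, with boron chelation of the resulting o-hydroxyketone preventing a second acylation.

Step 2
Reactants: 3 2,5-dihydroxybenzaldehyde
Product: 4 2,5-bis(benzyloxy)benzaldehyde
Conditions: BnBr (2.3 equiv), K2CO3 (3 equiv), DMF, N2, 60 °C
Reagents that add atoms: benzyl bromide, BrCc1ccccc1
Why: Williamson ether synthesis on both phenols, where warm DMF also carries the chelated 2-OH through and nitrogen keeps the hydroquinone from autoxidising before it is capped.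

Step 3
Reactants: 2 1-(6-hydroxy-2,3,4-trimethoxyphenyl)ethan-1-one; 4 2,5-bis(benzyloxy)benzaldehyde
Product: 5 (E)-3-[2,5-bis(benzyloxy)phenyl]-1-(6-hydroxy-2,3,4-trimethoxyphenyl)prop-2-en-1-one
Conditions: KOH (excess), EtOH–THF, rt; then 1 M HCl
Reagents that add atoms: none
Why: Claisen–Schmidt aldol condensation between the only enolisable ketone and a non-enolisable aldehyde, with E1cB dehydration giving the thermodynamically preferred E enone.

Step 4
Reactants: 5 (E)-3-[2,5-bis(benzyloxy)phenyl]-1-(6-hydroxy-2,3,4-trimethoxyphenyl)prop-2-en-1-one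
Product: 6 2-[2,5-bis(benzyloxy)phenyl]-5,6,7-trimethoxy-4H-chromen-4-one
Conditions: I2 (10 mol %), DMSO, 120 °C; aq. Na2S2O3 wash
Reagents that add atoms: none
Why: Iodine-catalysed oxidative cyclisation of a 2'-hydroxychalcone to a flavone, in which the phenol oxygen closes ring C on Cβ in a 6-endo mode, loss of HI sets up C2=C3, and DMSO reoxidises HI to I2 as terminal oxidant.

Step 5
Reactants: 6 2-[2,5-bis(benzyloxy)phenyl]-5,6,7-trimethoxy-4H-chromen-4-one
Product: 7 2-(2,5-dihydroxyphenyl)-5-hydroxy-6,7-dimethoxy-4H-chromen-4-one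
Conditions: BCl3 (about 5 equiv), pentamethylbenzene (6 equiv), CH2Cl2, −78 °C → 0 °C; then H2O
Reagents that add atoms: none
Why: Lewis acid debenzylation of the aryl benzyl ethers at low temperature, with pentamethylbenzene trapping the benzyl cation so that C8 and ring B are not C-benzylated, followed on warming by carbonyl-directed demethylation of O5 only, because boron chelates between O4 and O5 while the 6- and 7-methyl ethers lack such assistance.

Step 6
Reactants: 7 2-(2,5-dihydroxyphenyl)-5-hydroxy-6,7-dimethoxy-4H-chromen-4-one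
Product: 8 2-[2,5-bis(pivaloyloxy)phenyl]-5-hydroxy-6,7-dimethoxy-4H-chromen-4-one
Conditions: PivCl (2.2 equiv), pyridine, CH2Cl2, 0 °C → rt
Reagents that add atoms: pivaloyl chloride, CC(C)(C)C(=O)Cl
Why: Chemoselective O-acylation, since the two ring B phenols are free nucleophiles whereas O5–H is hydrogen-bonded to the C4 carbonyl and flanked by 6-OMe, so a bulky acyl chloride dosed just above two equivalents should leave it free.

Step 7
Reactants: 8 2-[2,5-bis(pivaloyloxy)phenyl]-5-hydroxy-6,7-dimethoxy-4H-chromen-4-one
Product: 10 2-[2,5-bis(pivaloyloxy)phenyl]-6,7,8,8-tetramethoxy-4H-chromene-4,5(8H)-dione, via 8-methoxy-5-hydroxyflavone bis-pivalate 9 (not isolated)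
Conditions: PhI(OAc)2 (2.4 equiv), anhydrous MeOH–CH2Cl2 (3:1), 0 °C → rt; aq. NaHCO3 wash, Et3N-deactivated silica or use crude
Reagents that add atoms: methanol, CO
Why: O5–H exchanges for acetate on trivalent iodine, methanol attacks C8 as iodobenzene and acetate depart, and loss of the C8 proton rearomatises to 9; as a p-methoxyphenol, 9 is oxidised more readily than 8, so the reaction is driven on with more than two equivalents of oxidant until a second methanol is captured at the now methoxy-stabilised C8 to give 10 as the single end point. This is the known hypervalent iodine oxidation of para-unsubstituted phenols, o-acylphenols included, in methanol to p-quinone monoketals. No ring closes and no stereocentre forms, because C8 carries two identical methoxy groups. The selectivity needed is attack at C8–H rather than ipso at C6, the path by which 2-methoxyphenols often give o-quinone monoketals; here 6-OMe is squeezed between O5 and 7-OMe and twisted out of the ring plane, which makes it a weak cation stabiliser, a ketal at C6 would be a crowded fully substituted carbon, and only the C8 path is made irreversible by proton loss and a second oxidation whose para preference (p-OMe over o-OMe) is well established. Any o-quinone monoketal that does form is returned to 8 by the zinc reduction of step 8 and can be recycled. Ring B has no free phenol and is electron-poor as the bis-pivalate, and methanol with the liberated AcOH touches neither the pivalates nor the C2=C3 bond of ring C.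

Step 8
Reactants: 10 2-[2,5-bis(pivaloyloxy)phenyl]-6,7,8,8-tetramethoxy-4H-chromene-4,5(8H)-dione
Product: 9 2-[2,5-bis(pivaloyloxy)phenyl]-5-hydroxy-6,7,8-trimethoxy-4H-chromen-4-one
Conditions: Zn dust (5 equiv), glacial AcOH, dry THF, 0 °C → rt, short contact time
Reagents that add atoms: none
Why: Dissolving-metal reduction of a p-quinone monoketal, in which two-electron transfer to the C5 dienone gives a dienolate that expels one C8 methoxide and rearomatises, so the O5–H/O8–Me pattern needs no methylating agent, while dry, cold and brief conditions keep ketal hydrolysis and reduction of ring C out of play.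

Step 9
Reactants: 9 2-[2,5-bis(pivaloyloxy)phenyl]-5-hydroxy-6,7,8-trimethoxy-4H-chromen-4-one
Product: 11 5,2',5'-trihydroxy-6,7,8-trimethoxyflavone
Conditions: K2CO3 (4 equiv), degassed MeOH, Ar, rt; then 1 M HCl to pH 3–4 before exposure to air
Reagents that add atoms: none
Why: Base-mediated transesterification (methanolysis) of the two aryl pivalates, whose phenoxide leaving groups make them far more labile than the methyl ethers, with oxygen excluded and acid added first because the liberated ring B hydroquinone would otherwise autoxidise in base.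

## Compound list

1 | 3,4,5-trimethoxyphenol | COc1cc(O)cc(OC)c1OC | starting material
2 | 1-(6-hydroxy-2,3,4-trimethoxyphenyl)ethan-1-one | CC(=O)c1c(O)cc(OC)c(OC)c1OC | intermediate
3 | 2,5-dihydroxybenzaldehyde | O=Cc1cc(O)ccc1O | starting material
4 | 2,5-bis(benzyloxy)benzaldehyde | O=Cc1cc(OCc2ccccc2)ccc1OCc1ccccc1 | intermediate
5 | (E)-3-[2,5-bis(benzyloxy)phenyl]-1-(6-hydroxy-2,3,4-trimethoxyphenyl)prop-2-en-1-one | COc1cc(O)c(C(=O)/C=C/c2cc(OCc3ccccc3)ccc2OCc2ccccc2)c(OC)c1OC | intermediate
6 | 2-[2,5-bis(benzyloxy)phenyl]-5,6,7-trimethoxy-4H-chromen-4-one | COc1cc2oc(-c3cc(OCc4ccccc4)ccc3OCc3ccccc3)cc(=O)c2c(OC)c1OC | intermediate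
7 | 2-(2,5-dihydroxyphenyl)-5-hydroxy-6,7-dimethoxy-4H-chromen-4-one | COc1cc2oc(-c3cc(O)ccc3O)cc(=O)c2c(O)c1OC | intermediate
8 | 2-[2,5-bis(pivaloyloxy)phenyl]-5-hydroxy-6,7-dimethoxy-4H-chromen-4-one | COc1cc2oc(-c3cc(OC(=O)C(C)(C)C)ccc3OC(=O)C(C)(C)C)cc(=O)c2c(O)c1OC | intermediate
9 | 2-[2,5-bis(pivaloyloxy)phenyl]-5-hydroxy-6,7,8-trimethoxy-4H-chromen-4-one (transient in step 7, isolated in step 8) | COc1c(OC)c(O)c2c(=O)cc(-c3cc(OC(=O)C(C)(C)C)ccc3OC(=O)C(C)(C)C)oc2c1OC | intermediate
10 | 2-[2,5-bis(pivaloyloxy)phenyl]-6,7,8,8-tetramethoxy-4H-chromene-4,5(8H)-dione | COC1=C(OC)C(OC)(OC)C2=C(C1=O)C(=O)C=C(c3cc(OC(=O)C(C)(C)C)ccc3OC(=O)C(C)(C)C)O2 | intermediate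
11 | 5,2',5'-trihydroxy-6,7,8-trimethoxyflavone | COc1c(OC)c(O)c2c(=O)cc(-c3cc(O)ccc3O)oc2c1OC | target

## Step count and risks

Total step count: 9.
Longest linear sequence: 8 steps (1 → 2 → 5 → 6 → 7 → 8 → 10 → 9 → 11; the branch from 3 is equally long).

**Step 7.**
- What may go wrong: methanol may be captured ipso at C6 instead of at C8. Ligand exchange at the strongly chelated O5–H may be sluggish. The ketal may hydrolyse during isolation.
- Fallback, from 8 back to 11: replace oxidative dearomatisation by halogenation and copper-mediated C–O coupling. NBS in MeCN at 0 °C should brominate the single open, phenol-activated ring A position, with ring B deactivated by its esters, to give 8-bromo-2-[2,5-bis(pivaloyloxy)phenyl]-5-hydroxy-6,7-dimethoxy-4H-chromen-4-one F1.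
- Ullmann-type methoxylation (NaOMe in excess, CuBr, DMF–MeOH, 110 °C, Ar, acidic quench) should then exchange bromide for methoxide. It also methanolyses both pivalates in the same pot, so it arrives directly at 11 and bypasses 9 and 10.

**Step 8.**
- What may go wrong: acid-promoted hydrolysis of the ketal may outrun electron transfer, which would lose the O8 methyl group. Prolonged contact with zinc may begin to reduce ring C.
- Fallback, from 10 back to 9: accept the hydrolysis and re-install the methyl group by chelation-controlled alkylation. Aqueous oxalic acid in THF should convert 10 into 2-[2,5-bis(pivaloyloxy)phenyl]-6,7-dimethoxy-4H-chromene-4,5,8-trione F2.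
- Na2S2O4 in EtOAc–water should reduce F2 to 2-[2,5-bis(pivaloyloxy)phenyl]-5,8-dihydroxy-6,7-dimethoxy-4H-chromen-4-one F3.
- MeI (1.05 equiv) with K2CO3 in acetone under Ar should methylate only the non-chelated 8-OH and give 9.

**Step 5.**
- What may go wrong: demethylation may continue at O6 once boron sits on O5. Debenzylation may be incomplete. The benzyl cation may be transferred to C8 or ring B.
- Fallback, from 6 back to 8: separate the two deprotections and move the acylation between them, so that neither a selective acylation nor a large excess of Lewis acid is needed. Hydrogenolysis (H2, Pd/C, EtOAc–MeOH) should give 2-(2,5-dihydroxyphenyl)-5,6,7-trimethoxy-4H-chromen-4-one F4.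
- Exhaustive acylation (PivCl, pyridine, DMAP) should give 2-[2,5-bis(pivaloyloxy)phenyl]-5,6,7-trimethoxy-4H-chromen-4-one F5.
- BCl3 dosed near one equivalent (CH2Cl2, −20 °C → 0 °C) should remove only the peri O5 methyl and give 8, bypassing 7.

## Further compounds

F1 | step 7 | 8-bromo-2-[2,5-bis(pivaloyloxy)phenyl]-5-hydroxy-6,7-dimethoxy-4H-chromen-4-one | COc1c(Br)c2oc(-c3cc(OC(=O)C(C)(C)C)ccc3OC(=O)C(C)(C)C)cc(=O)c2c(O)c1OC
F2 | step 8 | 2-[2,5-bis(pivaloyloxy)phenyl]-6,7-dimethoxy-4H-chromene-4,5,8-trione | COC1=C(OC)C(=O)C2=C(C1=O)C(=O)C=C(c3cc(OC(=O)C(C)(C)C)ccc3OC(=O)C(C)(C)C)O2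
F3 | step 8 | 2-[2,5-bis(pivaloyloxy)phenyl]-5,8-dihydroxy-6,7-dimethoxy-4H-chromen-4-one | COc1c(OC)c(O)c2c(=O)cc(-c3cc(OC(=O)C(C)(C)C)ccc3OC(=O)C(C)(C)C)oc2c1O
F4 | step 5 | 2-(2,5-dihydroxyphenyl)-5,6,7-trimethoxy-4H-chromen-4-one | COc1cc2oc(-c3cc(O)ccc3O)cc(=O)c2c(OC)c1OC
F5 | step 5 | 2-[2,5-bis(pivaloyloxy)phenyl]-5,6,7-trimethoxy-4H-chromen-4-one | COc1cc2oc(-c3cc(OC(=O)C(C)(C)C)ccc3OC(=O)C(C)(C)C)cc(=O)c2c(OC)c1OC
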